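(The data were generated by integration with constants of no real substance; noise was put on by code.)

**Reagent cap.** It is tempting to take the reagent charge as the ceiling of a flask, but the south-east run stopped below it.

| flask | starting material | reagent | free catalyst | remark | time |
|---|---|---|---|---|---|
| north-east | 0.53 mM | 3.6 mM (fed, over 30 s) | 11 µM | run made earlier |  |
| south-east | 4.5 mM | 3.6 mM (fed, over 30 s) | 11 µM | run made earlier |  |
| delta | 2.0 mM | 3.60 mM (fed, over 30 s) | 11 µM |  | 10 min |
| beta | 1.2 mM | 3.60 mM (fed, over 30 s) | 11 µM |  | 10 min |
| zeta | 4.0 mM | 3.60 mM (fed, over 30 s) | 11 µM |  | 10 min |
| theta | 0.60 mM | 3.60 mM (fed, over 30 s) | 11 µM |  | 10 min |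
| alpha | 6.0 mM | 3.60 mM (fed, over 30 s) | 11 µM |  | 10 min |

| run | time / min | product / % | starting material / % |
|---|---|---|---|
| north-east | 0.833 | 97 | 1 |
| north-east | 1.50 | 98 | 2 |
| north-east | 3.00 | 97 | 0 |
| north-east | 5.00 | 99 | 4 |
| north-east | 10.0 | 98 | 2 |
| south-east | 0.833 | 20 | 54 |
| south-east | 1.50 | 46 | 33 |
| south-east | 3.00 | 72 | 0 |
| south-east | 5.00 | 72 | 0 |
| south-east | 10.0 | 70 | 0 |

(readings scatter by 2 percentage points)

1. the flasks by amount of product, in percent of the starting material charged, highest first, at 10 min (delta / beta / zeta / theta / alpha)
2. the amount of product, in percent of the starting material charged of the flask you put first, at 10 min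
3. the amount of product, in percent of the starting material charged of the flask you put last, at 10 min



**Main step.** I began with the main step by itself and assumed one reagent per product. Then Y, the fraction of the charge left for product, is the lesser of one and c_B/c_A, the reagent charge over the starting material charge. In the south-east run that cap is 80.0%, yet product stopped at 72%, lower, with starting material at 0%. A second process was taking starting material.

**Side path.** At 0.833 min the south-east flask already lacked 26.0% of its charge, against 28.0% at the plateau, so the loss came early, with starting material still at 54%. The next reading of product stood at 46%, up from 20%. I assumed that the catalysed pace was zero order in starting material and that the loss was second order. The ratio of lost to made, (1−Y)/Y, should then go with the square of the charge.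

**Even charge.** From the south-east plateau I got 7.22 mM. This is c*, the even charge, at which as much starting material is lost as becomes product. Y is then one over one plus the square of c_A/c*. For the north-east run this gives 99.5%, against a reading of 98%, with a scatter of 2 percentage points.

**My reckoning.** Theta came to 99.3%, beta to 97.3%, delta to 92.9% and zeta to 76.5%. For alpha the square law gave 59.1%, just under its reagent cap of 60.0%, so I committed to the lesser. The forecast gave theta > beta > delta > zeta > alpha, with 97% (94% to 99.5%) and 57% (48% to 61%), holding that “the fractional loss should scale roughly with charge”, where my square law differs.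

**The result.** At 10 min the flasks stood in the order theta > beta > delta > zeta > alpha.

    reagent + free catalyst → catalyst intermediate A (k = 2420 M⁻¹ s⁻¹)
    catalyst intermediate A ⇌ catalyst intermediate B (K = 1.81, k = 7.08 s⁻¹)
    starting material + catalyst intermediate B → catalyst intermediate C (k = 54300 M⁻¹ s⁻¹)
    catalyst intermediate C → free catalyst + product (k = 7.96 s⁻¹)
    2 starting material → homo dimer (k = 0.784 M⁻¹ s⁻¹)

**Put to use.** Theta gave 98.6% against my 99.3%. Alpha, reckoned at 59.1%, gave 60.0%, with reagent down to 0% of its charge and 38.1% of the starting material charged held in homo dimer. With c* at 7.22 mM, the neighbour of theta charged with 2.4 mM of starting material reckoned at 90.0%, and it gave 87.9%.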